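All runs are simulated with made-up constants; the scatter is artificial.

Taking the logarithm of a falling curve is an easy step, so I began with the tails of the two earlier runs.

| setting | east | north-east | flask |
|---|---|---|---|
| starting material | 0.80 M | 0.80 M | 0.80 M |
| protic impurity | 0.056 M | 0.088 M | 0.0400 M |
| remark | run made earlier | run made earlier |  |
| time |  |  | 15 h |

- east (time / h: target / %): 0.667: 10.3; 1.33: 14.9; 2.00: 18.9; 3.00: 19.1; 5.00: 16.0; 10.0: 5.8
- north-east (time / h: target / %): 0.667: 9.4; 1.33: 16.0; 2.00: 17.5; 3.00: 18.1; 5.00: 14.7; 10.0: 6.6

(scatter of a reading: 0.5 percentage points)



* when, up to 15 h, the flask holds most target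
* the amount of target, in percent of the starting material charged, at that time

Between 5.00 h and 10.0 h the common logarithm of the target fell by 0.441 in the east run and by 0.348 in the north-east run. Pooled, that gave 12.7 h as the decade time, the hours in which that logarithm falls by one.

Two first-order steps in series, with none of the intermediate at the start, peak before the lifetime of the slower step; taking the tails as that step, I read its lifetime as the decade time over 2.3, so my upper bound was 5.51 h. My lower bound was 2.00 h, since both runs were still rising up to that reading.

To tighten the bracket, I interpolated the slope between readings to zero. That put the peak at 2.67 h in the east run and 2.89 h in the north-east run, a gap I could not tell from the scatter. For the flask, at 0.0500 equivalents of protic impurity, I committed to their mean, 2.78 h.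

The forecast gave 2.4 h and 19.6%, holding that “Nothing suggests a later maximum”, which placed it inside my bounds but earlier than the tightened pair.

The flask peaked at 2.84 h with 19.2%.

    starting material → target (k = 0.200 h⁻¹)
    starting material → side product A (k = 0.280 h⁻¹)
    starting material + target → side product B (k = 0.110 M⁻¹ h⁻¹)
    starting material + protic impurity → quenched substrate (k = 2.20 M⁻¹ h⁻¹)
    target → over-reaction product (k = 0.220 h⁻¹)

At 15.0 h the flask made target at 0.0226 of the rate at which it used it up. From 10.9% at 7.50 h, the decade time gives 2.80% at 15.0 h, and the flask held 2.36%. A second flask with the same charges was read at 2.5 d. From that 2.36% the decade time leaves <0.001%, and it held 0%.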